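**Strategy.** The central tetrasubstituted benzene ring carries, on two adjacent ring carbons, the arylethynyl C(sp) and the exocyclic quinone-methide carbon, flanked by the methyl-bearing carbon and the 4-hydroxyphenyl-bearing carbon. Both bonds are cut at once, back to 3-chloro-6-methylbenzyne, 4-ethynylanisole and CO2. One copper-catalysed operation joins them: the acetylide adds next to the methyl, the arylcopper takes up CO2 next to chlorine, and iodomethane fixes the carboxyl as its methyl ester. The precursor is an ortho-(trimethylsilyl)aryl triflate with chlorine beside the triflate and methyl beside silicon. Chlorine steers the addition and later becomes the Suzuki handle; the ester carbon becomes the quinone-methide carbon after two aryllithium additions and global demethylation.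

Key step: step 4

Remark: the target carries no stereocentre, and the cyclohexadienone end of the exocyclic double bond is symmetric, so no alkene geometry has to be set; possible hindered-rotation isomers are taken as not resolved.

Step 1
Reactants: 1 2-chloro-5-methylphenol
Product: 2 2-chloro-5-methylphenyl propan-2-ylcarbamate
Conditions: i-PrNCO, Et3N (cat.), CH2Cl2, rt
Reagents that add atoms: isopropyl isocyanate, CC(C)N=C=O
Why: Base-catalysed addition of the phenol O–H to the isocyanate (carbamoylation) should cleanly install a secondary carbamate, chosen over a dialkyl carbamate because it directs ortho-metalation once N-silylated and can later be removed under mild E1cB conditions that spare an aryl–silicon bond.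

Step 2
Reactants: 2 2-chloro-5-methylphenyl propan-2-ylcarbamate
Product: 6 6-chloro-3-methyl-2-(trimethylsilyl)phenyl propan-2-ylcarbamate, via N-silyl carbamate 3 (not isolated), via aryllithium 4 (not isolated), via bis-silyl carbamate 5 (not isolated)
Conditions: TBSOTf, TMEDA, Et2O, 0 °C → rt; then n-BuLi (2 equiv), TMEDA, −78 °C; then TMSCl, −78 °C → rt; aq. NaHSO4
Reagents that add atoms: chlorotrimethylsilane, C[Si](C)(C)Cl
Why: Directed ortho-metalation should work because the N-silylated carbamate formed in the flask masks the N–H and guides n-BuLi to the only free ortho position (between the carbamate oxygen and the methyl group, the other ortho carbon carrying chlorine, which tolerates butyllithium at −78 °C), after which silyl quench and acidic work-up, which removes the labile N-silyl group, give the C-silyl carbamate.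

Step 3
Reactants: 6 6-chloro-3-methyl-2-(trimethylsilyl)phenyl propan-2-ylcarbamate
Product: 8 6-chloro-3-methyl-2-(trimethylsilyl)phenyl trifluoromethanesulfonate, via silyl phenol 7 (not isolated)
Conditions: DBU, Et2NH, MeCN, 40 °C; then PhNTf2, rt
Reagents that add atoms: N-phenylbis(trifluoromethanesulfonimide), O=S(=O)(N(c1ccccc1)S(=O)(=O)C(F)(F)F)C(F)(F)F
Why: E1cB cleavage of the secondary carbamate (N-deprotonation and loss of isopropyl isocyanate, which diethylamine scavenges as the urea) frees the phenoxide without touching the aryl–silicon bond, and O-sulfonylation of that phenoxide by PhNTf2 in the same flask should give the aryl triflate.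

Step 4
Reactants: 8 6-chloro-3-methyl-2-(trimethylsilyl)phenyl trifluoromethanesulfonate; 9 4-ethynylanisole; 10 carbon dioxide
Product: 15 methyl 6-chloro-2-[(4-methoxyphenyl)ethynyl]-3-methylbenzoate, via copper acetylide 11 (not isolated), via 3-chloro-6-methylbenzyne 12 (not isolated), via arylcopper 13 (not isolated), via cesium benzoate 14 (not isolated)
Conditions: (IPr)CuCl [IPr = 1,3-bis(2,6-diisopropylphenyl)imidazol-2-ylidene] (10 mol %), CsF, Cs2CO3, CO2 (1 atm), MeCN, rt; then MeI, rt, same flask
Reagents that add atoms: iodomethane, CI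
Why: Fluoride attacks silicon and triflate leaves, releasing benzyne 12 at room temperature, while carbonate and the monovalent copper catalyst turn alkyne 9 into acetylide 11; syn-carbocupration of the strained triple bond gives arylcopper 13, whose copper–carbon bond inserts CO2 to a copper carboxylate that exchanges with the base to cesium benzoate 14 and returns the acetylide. The closest known reaction type is the NHC–copper-catalysed three-component coupling of arynes, terminal alkynes and CO2, which normally runs on to isocoumarins; here the mixture is kept at room temperature and the carboxylate is O-methylated in the same flask (SN2 of a cesium carboxylate on iodomethane) before lactonisation onto the alkyne can set in. Iodomethane is held back until the triflate is consumed, so that it can neither methylate arylcopper 13 nor trap a propiolate formed reversibly from 11 and CO2. No ring is closed and no stereocentre is formed. The step needs regioselective carbocupration: the inductively withdrawing chlorine distorts the aryne so that the carbon remote from it, the one next to methyl, is the electrophilic terminus, which places the acetylide there and copper, then the carboxyl group, on the carbon ortho to chlorine, a bias expected to outweigh the small steric preference of the methyl group.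

Step 5
Reactants: 15 methyl 6-chloro-2-[(4-methoxyphenyl)ethynyl]-3-methylbenzoate; 16 4-methoxyphenylboronic acid
Product: 17 methyl 4'-methoxy-3-[(4-methoxyphenyl)ethynyl]-4-methyl-[1,1'-biphenyl]-2-carboxylate
Conditions: Pd(OAc)2 (cat.), SPhos, K3PO4, toluene/H2O, 100 °C
Reagents that add atoms: none
Why: In this Suzuki–Miyaura coupling the electron-rich dialkylbiarylphosphine should let zerovalent palladium insert into the ester-activated aryl chloride, while the mild phosphate base leaves the hindered methyl ester and the internal alkyne untouched.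

Step 6
Reactants: 17 methyl 4'-methoxy-3-[(4-methoxyphenyl)ethynyl]-4-methyl-[1,1'-biphenyl]-2-carboxylate; 18 4-bromoanisole
Product: 21 bis(4-methoxyphenyl){4'-methoxy-3-[(4-methoxyphenyl)ethynyl]-4-methyl-[1,1'-biphenyl]-2-yl}methanol, via 4-methoxyphenyllithium 19 (not isolated), via diaryl ketone 20 (not isolated)
Conditions: 18 (3.0 equiv), n-BuLi (2.9 equiv), THF, −78 °C; then 17 (1.0 equiv), −78 → 0 °C; H2O
Reagents that add atoms: 4-bromoanisole, the second of the two equivalents of 18 that end up in 21 (it supplies the second 4-methoxyphenyl group through 19), COc1ccc(Br)cc1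
Why: Twofold 1,2-addition of the aryllithium, made by bromine–lithium exchange and used in excess so that one equivalent displaces methoxide to give ketone 20 and a second equivalent adds to that ketone, should give the triarylcarbinol, since neither carbonyl stage has an α-hydrogen to divert the small, strongly nucleophilic reagent into enolisation.

Step 7
Reactants: 21 bis(4-methoxyphenyl){4'-methoxy-3-[(4-methoxyphenyl)ethynyl]-4-methyl-[1,1'-biphenyl]-2-yl}methanol
Product: 23 selaginellin U, via tetraphenol carbinol 22 (not isolated)
Conditions: BBr3, CH2Cl2, −78 °C → rt; then H2O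
Reagents that add atoms: none
Why: Lewis-acid cleavage of the four aryl methyl ethers and hydrolytic work-up free the phenols, and the triarylcarbinol bearing two para-hydroxyphenyl groups should lose water spontaneously through its stabilised triarylmethyl cation to the conjugated para-quinone methide, only one product being possible because those two aryl groups are equivalent.

**Compound list**

1 | 2-chloro-5-methylphenol | Cc1ccc(Cl)c(O)c1 | starting material
2 | 2-chloro-5-methylphenyl propan-2-ylcarbamate | Cc1ccc(Cl)c(OC(=O)NC(C)C)c1 | intermediate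
3 | 2-chloro-5-methylphenyl N-(tert-butyldimethylsilyl)-N-(propan-2-yl)carbamate | Cc1ccc(Cl)c(OC(=O)N(C(C)C)[Si](C)(C)C(C)(C)C)c1 | intermediate
4 | 6-lithio derivative of 3 (lithium between the carbamate oxygen and the methyl group) | Cc1ccc(Cl)c(OC(=O)N(C(C)C)[Si](C)(C)C(C)(C)C)c1[Li] | intermediate
5 | 6-chloro-3-methyl-2-(trimethylsilyl)phenyl N-(tert-butyldimethylsilyl)-N-(propan-2-yl)carbamate | Cc1ccc(Cl)c(OC(=O)N(C(C)C)[Si](C)(C)C(C)(C)C)c1[Si](C)(C)C | intermediate
6 | 6-chloro-3-methyl-2-(trimethylsilyl)phenyl propan-2-ylcarbamate | Cc1ccc(Cl)c(OC(=O)NC(C)C)c1[Si](C)(C)C | intermediate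
7 | 6-chloro-3-methyl-2-(trimethylsilyl)phenol (present as its DBU-H salt) | Cc1ccc(Cl)c(O)c1[Si](C)(C)C | intermediate
8 | 6-chloro-3-methyl-2-(trimethylsilyl)phenyl trifluoromethanesulfonate | Cc1ccc(Cl)c(OS(=O)(=O)C(F)(F)F)c1[Si](C)(C)C | intermediate
9 | 4-ethynylanisole | COc1ccc(C#C)cc1 | starting material
10 | carbon dioxide | O=C=O | starting material
11 | (IPr)copper (4-methoxyphenyl)acetylide | COc1ccc(C#C[Cu]=C2N(c3c(C(C)C)cccc3C(C)C)C=CN2c2c(C(C)C)cccc2C(C)C)cc1 | intermediate
12 | 3-chloro-6-methylbenzyne | CC1=CC=C(Cl)C#C1 | intermediate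
13 | (IPr)copper 6-chloro-2-[(4-methoxyphenyl)ethynyl]-3-methylphenyl | COc1ccc(C#Cc2c(C)ccc(Cl)c2[Cu]=C2N(c3c(C(C)C)cccc3C(C)C)C=CN2c2c(C(C)C)cccc2C(C)C)cc1 | intermediate
14 | cesium 6-chloro-2-[(4-methoxyphenyl)ethynyl]-3-methylbenzoate | COc1ccc(C#Cc2c(C)ccc(Cl)c2C(=O)[O-])cc1.[Cs+] | intermediate
15 | methyl 6-chloro-2-[(4-methoxyphenyl)ethynyl]-3-methylbenzoate | COC(=O)c1c(Cl)ccc(C)c1C#Cc1ccc(OC)cc1 | intermediate
16 | 4-methoxyphenylboronic acid | COc1ccc(B(O)O)cc1 | starting material
17 | methyl 4'-methoxy-3-[(4-methoxyphenyl)ethynyl]-4-methyl-[1,1'-biphenyl]-2-carboxylate | COC(=O)c1c(-c2ccc(OC)cc2)ccc(C)c1C#Cc1ccc(OC)cc1 | intermediate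
18 | 4-bromoanisole | COc1ccc(Br)cc1 | starting material
19 | 4-methoxyphenyllithium | [Li]c1ccc(OC)cc1 | intermediate
20 | (4-methoxyphenyl){4'-methoxy-3-[(4-methoxyphenyl)ethynyl]-4-methyl-[1,1'-biphenyl]-2-yl}methanone | COc1ccc(C#Cc2c(C)ccc(-c3ccc(OC)cc3)c2C(=O)c2ccc(OC)cc2)cc1 | intermediate
21 | bis(4-methoxyphenyl){4'-methoxy-3-[(4-methoxyphenyl)ethynyl]-4-methyl-[1,1'-biphenyl]-2-yl}methanol | COc1ccc(C#Cc2c(C)ccc(-c3ccc(OC)cc3)c2C(O)(c2ccc(OC)cc2)c2ccc(OC)cc2)cc1 | intermediate
22 | bis(4-hydroxyphenyl){4'-hydroxy-3-[(4-hydroxyphenyl)ethynyl]-4-methyl-[1,1'-biphenyl]-2-yl}methanol | Cc1ccc(-c2ccc(O)cc2)c(C(O)(c2ccc(O)cc2)c2ccc(O)cc2)c1C#Cc1ccc(O)cc1 | intermediate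
23 | selaginellin U, 4-[(4-hydroxyphenyl){4'-hydroxy-3-[(4-hydroxyphenyl)ethynyl]-4-methyl-[1,1'-biphenyl]-2-yl}methylidene]cyclohexa-2,5-dien-1-one | Cc1ccc(-c2ccc(O)cc2)c(C(=C2C=CC(=O)C=C2)c2ccc(O)cc2)c1C#Cc1ccc(O)cc1 | target

**Step count.** Total: 7 steps. Longest linear sequence: 7 steps, from 1 to 23.

**Steps most likely to fail**

Step 4. The cesium carboxylate may lactonise onto the neighbouring alkyne under copper catalysis before it is methylated. The doubly flanked arylcopper may be protonated by alkyne or hydrogencarbonate faster than it takes up CO2. The carbocupration may also not be fully regioselective. The fallback sets out from 8 and 9 and comes back at 15. Alkyne 9 would be brominated with NBS and catalytic AgNO3 in acetone to 1-(bromoethynyl)-4-methoxybenzene F1. A CuBr-catalysed bromoalkynylation of aryne 12, released from 8 with KF and 18-crown-6 in THF, would add the alkynyl group next to methyl and bromine next to chlorine, giving 2-bromo-1-chloro-3-[(4-methoxyphenyl)ethynyl]-4-methylbenzene F2. Selective bromine–magnesium exchange with i-PrMgCl·LiCl in THF at −20 °C would give {6-chloro-2-[(4-methoxyphenyl)ethynyl]-3-methylphenyl}magnesium chloride F3, which would be acylated with methyl chloroformate to 15. In this variant no free carboxylate ever sits next to the alkyne.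

Step 6. Acyl substitution at an ester carbonyl flanked by an aryl and an arylethynyl group may be so slow that the sequence stalls at the ester or ketone stage while the excess aryllithium is consumed in other ways. The fallback sets out from 17 and comes back at 20 and then 21. DIBAL-H in CH2Cl2 would reduce the ester to {4'-methoxy-3-[(4-methoxyphenyl)ethynyl]-4-methyl-[1,1'-biphenyl]-2-yl}methanol F4. Dess–Martin oxidation would give 4'-methoxy-3-[(4-methoxyphenyl)ethynyl]-4-methyl-[1,1'-biphenyl]-2-carbaldehyde F5. Addition of commercial 4-methoxyphenylmagnesium bromide to this far less hindered aldehyde would give racemic (4-methoxyphenyl){4'-methoxy-3-[(4-methoxyphenyl)ethynyl]-4-methyl-[1,1'-biphenyl]-2-yl}methanol F6. A second Dess–Martin oxidation would give ketone 20, and addition of 19 premixed with anhydrous CeCl3 (organocerium addition) would give 21.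

Step 2. Metalation may take place beside chlorine and not at the crowded position between carbamate and methyl, or butyllithium may attack the carbamate carbonyl, so that silicon ends up on the wrong carbon or conversion stays low. The fallback sets out from 1 and comes back at 8. Ortho-selective bromination with NBS and catalytic i-Pr2NH in CH2Cl2 would give 2-bromo-6-chloro-3-methylphenol F7. O-silylation with hexamethyldisilazane would give (2-bromo-6-chloro-3-methylphenoxy)trimethylsilane F8. n-BuLi in THF at −78 °C would effect bromine–lithium exchange with immediate O-to-C silyl shift (retro-Brook rearrangement), giving lithium 6-chloro-3-methyl-2-(trimethylsilyl)phenolate F9, which Tf2O would convert into 8. Here the position of silicon is fixed by the position of bromine and not by a kinetic deprotonation.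

**Further compounds**

F1 | step 4 | 1-(bromoethynyl)-4-methoxybenzene | COc1ccc(C#CBr)cc1
F2 | step 4 | 2-bromo-1-chloro-3-[(4-methoxyphenyl)ethynyl]-4-methylbenzene | COc1ccc(C#Cc2c(C)ccc(Cl)c2Br)cc1
F3 | step 4 | {6-chloro-2-[(4-methoxyphenyl)ethynyl]-3-methylphenyl}magnesium chloride | COc1ccc(C#Cc2c(C)ccc(Cl)c2[Mg]Cl)cc1
F4 | step 6 | {4'-methoxy-3-[(4-methoxyphenyl)ethynyl]-4-methyl-[1,1'-biphenyl]-2-yl}methanol | COc1ccc(C#Cc2c(C)ccc(-c3ccc(OC)cc3)c2CO)cc1
F5 | step 6 | 4'-methoxy-3-[(4-methoxyphenyl)ethynyl]-4-methyl-[1,1'-biphenyl]-2-carbaldehyde | COc1ccc(C#Cc2c(C)ccc(-c3ccc(OC)cc3)c2C=O)cc1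
F6 | step 6 | racemic (4-methoxyphenyl){4'-methoxy-3-[(4-methoxyphenyl)ethynyl]-4-methyl-[1,1'-biphenyl]-2-yl}methanol | COc1ccc(C#Cc2c(C)ccc(-c3ccc(OC)cc3)c2C(O)c2ccc(OC)cc2)cc1
F7 | step 2 | 2-bromo-6-chloro-3-methylphenol | Cc1ccc(Cl)c(O)c1Br
F8 | step 2 | (2-bromo-6-chloro-3-methylphenoxy)trimethylsilane | Cc1ccc(Cl)c(O[Si](C)(C)C)c1Br
F9 | step 2 | lithium 6-chloro-3-methyl-2-(trimethylsilyl)phenolate | Cc1ccc(Cl)c([O-])c1[Si](C)(C)C.[Li+]
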